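The plan hinges on one bond of the cyclohexene: C1 (the CH carrying coumarin ring A) to the quaternary C6, which lies allylic to the C2=C3 double bond. Imagining the alkene carbon on C6 at the acid oxidation level turns the carbocycle into a 2-aryl-cyclohex-3-ene-1-carboxylic acid, the signature of an enolate Claisen ring contraction. One Ireland–Claisen shift of a δ-lactone silyl ketene acetal therefore makes C1–C6, closes the ring and fixes both stereocentres, relaying the carbinol centre of (R)-linalool through a forced boat. The precursor is a (6R)-3,6-dimethyl-δ-valerolactone carrying an (E)-2-(7-methoxycoumarin-6-yl)ethenyl group on its carbinol carbon; ring B is attached afterwards by cross-coupling.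

Key step: step 8

Remark: cyclohexene numbering is C1 (CH–ring A), C2=C3(CH3), C4, C5, C6 (quaternary). Commercial (R)-(−)-linalool of high enantiomeric purity is assumed, as its carbinol centre is the only source of absolute configuration. The CIP labels change from (1S,2S) in 16–18 to (1R,6R)/(1R,2R) in 19 and 23 only because substituent priorities change; no bond to a stereocentre is touched.

Step 1
Reactants: 1 (R)-linalool
Product: 3 (5R)-5-ethenyl-5-methyloxolan-2-ol (anomer mixture), via secondary ozonide 2 (not isolated)
Conditions: O3, CH2Cl2, −78 °C (Sudan Red 7B end point); then Me2S, −78 °C → rt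
Reagents that add atoms: ozone, [O-][O+]=O
Why: Chemoselective ozonolysis with reductive work-up: ozone attacks the electron-rich trisubstituted alkene far faster than the vinyl group on the oxygen-bearing carbon, Me2S reduces ozonide 2, and the hydroxy aldehyde closes to lactol 3 with the carbinol stereocentre untouched.

Step 2
Reactants: 3 (5R)-5-ethenyl-5-methyloxolan-2-ol
Product: 5 (6R)-6-ethenyl-6-methyloxan-2-ol (anomer mixture), via enol ether 4 (not isolated)
Conditions: Ph3P(CH2OMe)Cl, KOtBu (excess), THF, 0 °C → rt; then 1 M HCl (aq) added to the flask, rt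
Reagents that add atoms: (methoxymethyl)triphenylphosphonium chloride, COC[P+](c1ccccc1)(c1ccccc1)c1ccccc1.[Cl-]; water, O
Why: Wittig methoxymethylenation of the open-chain aldehyde tautomer of the lactol gives enol ether 4, whose acid hydrolysis in the same flask unveils the one-carbon-longer aldehyde that the tertiary alcohol traps as the six-membered lactol; no bond to the stereocentre is touched.

Step 3
Reactants: 5 (6R)-6-ethenyl-6-methyloxan-2-ol
Product: 6 (6R)-6-ethenyl-6-methyloxan-2-one
Conditions: TEMPO (cat.), PhI(OAc)2, CH2Cl2, rt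
Reagents that add atoms: none
Why: Oxoammonium (TEMPO) oxidation of a lactol to the lactone with PhI(OAc)2 as terminal oxidant, conditions that leave the vinyl group and the tertiary allylic C–O bond alone.

Step 4
Reactants: 6 (6R)-6-ethenyl-6-methyloxan-2-one
Product: 8 (6R)-6-ethenyl-3,6-dimethyloxan-2-one (both C3 epimers), via lithium enolate 7 (not isolated)
Conditions: LiN(iPr)2, THF, −78 °C; then MeI, −78 → −40 °C
Reagents that add atoms: iodomethane, CI
Why: Kinetic lactone enolate formation and C-alkylation with MeI at low temperature, where the enolate does not rearrange; the new C3 centre need not be controlled because it becomes trigonal again in step 8.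

Step 5
Reactants: 9 2-hydroxy-4-methoxybenzaldehyde
Product: 10 2-hydroxy-5-iodo-4-methoxybenzaldehyde
Conditions: ICl, AcOH, rt
Reagents that add atoms: iodine monochloride, ClI
Why: Electrophilic aromatic iodination directed para to the free phenol and ortho to the methoxy group (C5), the alternative C3 position being flanked by two substituents.

Step 6
Reactants: 10 2-hydroxy-5-iodo-4-methoxybenzaldehyde
Product: 12 6-iodo-7-methoxy-2H-chromen-2-one, via cinnamate ester 11 (not isolated)
Conditions: Ph3P=CHCO2Et, PhNEt2, reflux (ca. 215 °C)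
Reagents that add atoms: ethyl (triphenylphosphoranylidene)acetate, CCOC(=O)C=P(c1ccccc1)(c1ccccc1)c1ccccc1
Why: Wittig olefination of the salicylaldehyde followed, at the reflux temperature of diethylaniline, by E/Z isomerisation of cinnamate 11 and lactonisation with loss of ethanol, the standard one-flask coumarin synthesis.

Step 7
Reactants: 8 (6R)-6-ethenyl-3,6-dimethyloxan-2-one; 12 6-iodo-7-methoxy-2H-chromen-2-one
Product: 13 (6R)-6-[(E)-2-(7-methoxy-2-oxo-2H-chromen-6-yl)ethenyl]-3,6-dimethyloxan-2-one (both C3 epimers)
Conditions: Pd(OAc)2 (5 mol %), Ag2CO3, toluene, 90 °C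
Reagents that add atoms: none
Why: Mizoroki–Heck arylation in which the aryl group adds to the terminal vinyl carbon and syn β-hydride elimination from the benzylic CH2 gives the E-styrene; phosphine-free, silver-assisted conditions of the kind used to arylate allylic esters without losing the ester are chosen so that neither β-carboxylate elimination nor ionisation of the tertiary allylic C–O bond by zerovalent palladium disturbs the (6R) centre.

Step 8
Reactants: 13 (6R)-6-[(E)-2-(7-methoxy-2-oxo-2H-chromen-6-yl)ethenyl]-3,6-dimethyloxan-2-one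
Product: 16 (1S,2S)-2-(7-methoxy-2-oxo-2H-chromen-6-yl)-1,4-dimethylcyclohex-3-ene-1-carboxylic acid, via silyl ketene acetal 14 (not isolated), via trimethylsilyl ester 15 (not isolated)
Conditions: Me3SiCl, Et3N, THF, −78 °C; LiN(SiMe3)2 added last, −78 → 0 °C; then toluene, 70 °C; then 10% aq. citric acid, THF, rt
Reagents that add atoms: none
Why: Deprotonation at lactone C3 in the presence of Me3SiCl traps the enolate as cyclic silyl ketene acetal 14 (geometry fixed by the ring), and on warming the C3=C2–O1/C6–CH=CH(aryl) array undergoes a concerted [3,3]-sigmatropic Ireland–Claisen shift in which the lactone C6–O1 bond breaks as C3 bonds to the aryl-bearing alkene carbon, giving silyl ester 15 and, after mild hydrolysis, acid 16. The closest known reaction type is the ring-contracting ester-enolate Claisen rearrangement of 6-alkenyl δ-lactones to cyclohex-3-enecarboxylic acids. The six-membered carbocycle is closed pericyclically rather than by an ionic cyclisation: because the C4–C5 tether ties the two termini together, the only reachable geometry is a bicyclo[2.2.2]octane-like boat, suprafacial on both three-atom components. Both new stereocentres follow from that boat: the E-alkene points the aryl group toward the breaking C2–O1 bridge so that it ends cis to the carboxyl and trans to the ring methyl, and since the new bond forms on the face of the allyl unit that oxygen leaves, the (6R) carbinol centre dictates the (1S,2S) configuration while the C3 epimer mixture is erased on enolisation. The step needs enolisation of the δ-lactone beside the coumarin lactone of ring A, which has no α-hydrogen and should be spared by the hindered amide base at −78 °C under in situ silylation, and a concerted rather than ionising C–O cleavage, which the non-polar medium and moderate temperature favour.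

Step 9
Reactants: 16 (1S,2S)-2-(7-methoxy-2-oxo-2H-chromen-6-yl)-1,4-dimethylcyclohex-3-ene-1-carboxylic acid
Product: 18 (1S,2S)-2-(7-methoxy-2-oxo-2H-chromen-6-yl)-1,4-dimethylcyclohex-3-ene-1-carbaldehyde, via acid chloride 17 (not isolated)
Conditions: (COCl)2, DMF (cat.), CH2Cl2, 0 °C → rt, evaporate; then LiAlH(OtBu)3, THF, −78 °C
Reagents that add atoms: none
Why: Acyl chloride formation (Vilsmeier-type activation) and partial reduction with the bulky LiAlH(OtBu)3 (acyl chloride to aldehyde), which at −78 °C should react with the acyl chloride much faster than with the coumarin lactone; the α-carbon is quaternary, so nothing can epimerise.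

Step 10
Reactants: 18 (1S,2S)-2-(7-methoxy-2-oxo-2H-chromen-6-yl)-1,4-dimethylcyclohex-3-ene-1-carbaldehyde
Product: 19 7-methoxy-6-[(1R,6R)-3,6-dimethyl-6-[(E)-2-(4,4,5,5-tetramethyl-1,3,2-dioxaborolan-2-yl)ethenyl]cyclohex-2-en-1-yl]-2H-chromen-2-one
Conditions: CrCl2, LiI, Cl2CHBpin, THF, rt
Reagents that add atoms: 2-(dichloromethyl)-4,4,5,5-tetramethyl-1,3,2-dioxaborolane, CC1(C)OB(C(Cl)Cl)OC1(C)C
Why: Takai–Utimoto boryl-olefination: the geminal dichromium species generated from Cl2CHBpin by CrCl2 adds to the non-enolisable aldehyde and eliminates through the less hindered arrangement to give the E-alkenylboronate, while the coumarin lactone and the ring alkene are inert to divalent chromium.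

Step 11
Reactants: 20 7-hydroxycoumarin
Product: 21 7-hydroxy-8-iodo-2H-chromen-2-one
Conditions: I2, KI, 20% aq. NH3, rt
Reagents that add atoms: iodine, II
Why: Electrophilic iodination of the phenoxide at C8, the ortho position lying between the two ring oxygens, which is the usual site of substitution of 7-hydroxycoumarin under basic conditions.

Step 12
Reactants: 21 7-hydroxy-8-iodo-2H-chromen-2-one
Product: 22 8-iodo-7-methoxy-2H-chromen-2-one
Conditions: MeI, K2CO3, acetone, reflux
Reagents that add atoms: iodomethane, CI
Why: Williamson O-methylation of the phenol with MeI and K2CO3.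

Step 13
Reactants: 19 alkenylboronate of step 10; 22 8-iodo-7-methoxy-2H-chromen-2-one
Product: 23 8-[(E)-2-[(1R,2R)-2-(7-methoxy-2-oxo-2H-chromen-6-yl)-1,4-dimethylcyclohex-3-en-1-yl]ethenyl]-7-methoxy-2H-chromen-2-one (target)
Conditions: Pd(OAc)2 (5 mol %), SPhos, K3PO4, THF/H2O (10:1), 60 °C; dilute citric acid work-up
Reagents that add atoms: none
Why: Suzuki–Miyaura coupling that joins the two sp2 carbons with retention of the E geometry, a bulky biarylphosphine coping with the doubly ortho-substituted aryl iodide; mildly acidic work-up recloses any coumarin ring opened by the base, and no stereocentre is involved.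

Compound list
1 | (R)-linalool, (3R)-3,7-dimethylocta-1,6-dien-3-ol | C=C[C@](C)(O)CCC=C(C)C | starting material
2 | (3R)-5-(5,5-dimethyl-1,2,4-trioxolan-3-yl)-3-methylpent-1-en-3-ol (secondary ozonide) | C=C[C@](C)(O)CCC1OOC(C)(C)O1 | intermediate
3 | (5R)-5-ethenyl-5-methyloxolan-2-ol (anomer mixture) | C=C[C@@]1(C)CCC(O)O1 | intermediate
4 | (3R)-7-methoxy-3-methylhepta-1,6-dien-3-ol (E/Z mixture) | C=C[C@](C)(O)CCC=COC | intermediate
5 | (6R)-6-ethenyl-6-methyloxan-2-ol (anomer mixture) | C=C[C@@]1(C)CCCC(O)O1 | intermediate
6 | (6R)-6-ethenyl-6-methyloxan-2-one | C=C[C@@]1(C)CCCC(=O)O1 | intermediate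
7 | lithium (2R)-2-ethenyl-2-methyl-3,4-dihydro-2H-pyran-6-olate | C=C[C@@]1(C)CCC=C([O-])O1.[Li+] | intermediate
8 | (6R)-6-ethenyl-3,6-dimethyloxan-2-one (both C3 epimers) | C=C[C@@]1(C)CCC(C)C(=O)O1 | intermediate
9 | 2-hydroxy-4-methoxybenzaldehyde | COc1ccc(C=O)c(O)c1 | starting material
10 | 2-hydroxy-5-iodo-4-methoxybenzaldehyde | COc1cc(O)c(C=O)cc1I | intermediate
11 | ethyl (E)-3-(2-hydroxy-5-iodo-4-methoxyphenyl)prop-2-enoate | CCOC(=O)/C=C/c1cc(I)c(OC)cc1O | intermediate
12 | 6-iodo-7-methoxy-2H-chromen-2-one | COc1cc2oc(=O)ccc2cc1I | intermediate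
13 | (6R)-6-[(E)-2-(7-methoxy-2-oxo-2H-chromen-6-yl)ethenyl]-3,6-dimethyloxan-2-one (both C3 epimers) | O=C1O[C@@](C)(/C=C/c2cc3ccc(=O)oc3cc2OC)CCC1C | intermediate
14 | {[(2R)-2-[(E)-2-(7-methoxy-2-oxo-2H-chromen-6-yl)ethenyl]-2,5-dimethyl-3,4-dihydro-2H-pyran-6-yl]oxy}trimethylsilane | C[Si](C)(C)OC1=C(C)CC[C@](C)(/C=C/c2cc3ccc(=O)oc3cc2OC)O1 | intermediate
15 | trimethylsilyl (1S,2S)-2-(7-methoxy-2-oxo-2H-chromen-6-yl)-1,4-dimethylcyclohex-3-ene-1-carboxylate | COc1cc2oc(=O)ccc2cc1[C@@H]1C=C(C)CC[C@]1(C)C(=O)O[Si](C)(C)C | intermediate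
16 | (1S,2S)-2-(7-methoxy-2-oxo-2H-chromen-6-yl)-1,4-dimethylcyclohex-3-ene-1-carboxylic acid (aryl cis to carboxyl) | COc1cc2oc(=O)ccc2cc1[C@@H]1C=C(C)CC[C@]1(C)C(=O)O | intermediate
17 | (1S,2S)-2-(7-methoxy-2-oxo-2H-chromen-6-yl)-1,4-dimethylcyclohex-3-ene-1-carbonyl chloride | COc1cc2oc(=O)ccc2cc1[C@@H]1C=C(C)CC[C@]1(C)C(Cl)=O | intermediate
18 | (1S,2S)-2-(7-methoxy-2-oxo-2H-chromen-6-yl)-1,4-dimethylcyclohex-3-ene-1-carbaldehyde | COc1cc2oc(=O)ccc2cc1[C@@H]1C=C(C)CC[C@]1(C)C=O | intermediate
19 | 7-methoxy-6-[(1R,6R)-3,6-dimethyl-6-[(E)-2-(4,4,5,5-tetramethyl-1,3,2-dioxaborolan-2-yl)ethenyl]cyclohex-2-en-1-yl]-2H-chromen-2-one | COc1cc2oc(=O)ccc2cc1[C@@H]1C=C(C)CC[C@]1(C)/C=C/B1OC(C)(C)C(C)(C)O1 | intermediate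
20 | 7-hydroxycoumarin, 7-hydroxy-2H-chromen-2-one | O=c1ccc2ccc(O)cc2o1 | starting material
21 | 7-hydroxy-8-iodo-2H-chromen-2-one | O=c1ccc2ccc(O)c(I)c2o1 | intermediate
22 | 8-iodo-7-methoxy-2H-chromen-2-one | COc1ccc2ccc(=O)oc2c1I | intermediate
23 | 8-[(E)-2-[(1R,2R)-2-(7-methoxy-2-oxo-2H-chromen-6-yl)-1,4-dimethylcyclohex-3-en-1-yl]ethenyl]-7-methoxy-2H-chromen-2-one | COc1cc2oc(=O)ccc2cc1[C@@H]1C=C(C)CC[C@]1(C)/C=C/c1c(OC)ccc2ccc(=O)oc12 | target

Total step count: 13. Longest linear sequence: 9 steps (steps 1, 2, 3, 4, 7, 8, 9, 10, 13, from (R)-linalool).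

Steps most likely to fail

Step 8. The amide base or the lactone enolate may attack the coumarin of ring A before silylation is complete. The tertiary, styrene-activated C–O bond of the ketene acetal may also break heterolytically instead of in concert, which would leak stereochemical information or end in elimination to a dienoic acid. The fallback builds the cyclohexene by cycloaddition instead and sets out from 12. A Mizoroki–Heck reaction of 12 with 2-methylbut-3-en-2-ol (Pd(OAc)2, Bu4NCl, NaHCO3, DMF, 70 °C) should give 6-[(E)-3-hydroxy-3-methylbut-1-en-1-yl]-7-methoxy-2H-chromen-2-one F1. Dehydration of the tertiary allylic alcohol (MsCl, Et3N, CH2Cl2, 0 °C → rt) should give the diene 7-methoxy-6-[(E)-3-methylbuta-1,3-dien-1-yl]-2H-chromen-2-one F2. An enantioselective Diels–Alder reaction of F2 with excess methacrolein would follow, under a chiral oxazaborolidinium Lewis acid (B-o-tolyl oxazaborolidine from diphenylprolinol, activated with HNTf2, CH2Cl2, −78 °C). The 1-aryl and 3-methyl groups of the diene both direct bond formation to the product skeleton, and an endo-formyl transition state places the aryl group cis to the formyl group. With the catalyst enantiomer chosen accordingly, the route is rejoined at aldehyde 18.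

Step 7. After carbopalladation, β-carboxylate elimination (opening the lactone to an allyl-arene acid) may compete with β-hydride elimination. Zerovalent palladium may also ionise the tertiary allylic C–O bond and scramble or destroy the carbinol centre. The fallback performs the arylation on a free tertiary allylic alcohol and sets out from 8. Methanolysis of 8 (K2CO3, MeOH, rt) should give methyl (5R)-5-hydroxy-2,5-dimethylhept-6-enoate F3. A ligand-free phase-transfer Heck reaction of F3 with 12 (Pd(OAc)2, Bu4NCl, NaHCO3, DMF, 70 °C) should give methyl (5R,6E)-5-hydroxy-7-(7-methoxy-2-oxo-2H-chromen-6-yl)-2,5-dimethylhept-6-enoate F4, since hydroxyl is not lost from such intermediates. Base-catalysed relactonisation (DBU cat., toluene, 80 °C, removal of methanol) returns to 13.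

Step 9. The hindered acyl chloride may be reduced sluggishly, so that over-reduction to the neopentyl alcohol or hydride attack on the coumarin lactone begins to compete. The fallback reduces fully and re-oxidises, setting out from 17. NaBH4 in THF/DMF at −20 °C, which converts acyl chlorides to primary alcohols rapidly and leaves the coumarin largely untouched at this temperature, should give 6-[(1R,6S)-6-(hydroxymethyl)-3,6-dimethylcyclohex-2-en-1-yl]-7-methoxy-2H-chromen-2-one F5. Oxidation of F5 with Dess–Martin periodinane (CH2Cl2, NaHCO3, rt) returns to aldehyde 18.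

Further compounds
F1 | step 8 | 6-[(E)-3-hydroxy-3-methylbut-1-en-1-yl]-7-methoxy-2H-chromen-2-one | COc1cc2oc(=O)ccc2cc1/C=C/C(C)(C)O
F2 | step 8 | 7-methoxy-6-[(E)-3-methylbuta-1,3-dien-1-yl]-2H-chromen-2-one | COc1cc2oc(=O)ccc2cc1/C=C/C(C)=C
F3 | step 7 | methyl (5R)-5-hydroxy-2,5-dimethylhept-6-enoate (both C2 epimers) | C=C[C@](C)(O)CCC(C)C(=O)OC
F4 | step 7 | methyl (5R,6E)-5-hydroxy-7-(7-methoxy-2-oxo-2H-chromen-6-yl)-2,5-dimethylhept-6-enoate (both C2 epimers) | COc1cc2oc(=O)ccc2cc1/C=C/[C@](C)(O)CCC(C)C(=O)OC
F5 | step 9 | 6-[(1R,6S)-6-(hydroxymethyl)-3,6-dimethylcyclohex-2-en-1-yl]-7-methoxy-2H-chromen-2-one | COc1cc2oc(=O)ccc2cc1[C@@H]1C=C(C)CC[C@]1(C)CO
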